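**Retrosynthetic overview**
1. Caespitane 13 ⇒ bromohydrin 11 (1,2-bromine shift through a bromonium ion, chloride capture) ⇒ epoxide 10 ⇒ cyclohexene 9.
2. Cyclohexene 9 ⇒ ring-closing metathesis of the acyclic 1,7-diene 8: the ring bond between the CHBr carbon and the C(CH3)Cl carbon is made as the ring C=C.
3. Enabling feature: in the cyclohexane the bromine-bearing CH and the chlorine-bearing C(CH3) are adjacent with Br and Cl trans, the footprint of anti addition to a 1-methylcyclohexene double bond. The ring CH that carries the oxane lies between two CH2 arms, so the ring opens to an allyl arm and a 3-methylbut-3-enyl arm.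
4. Diene 8 ⇒ triflate 6 + 2-methylallyl Grignard ⇒ bromo-oxane 5 ⇒ 6-endo bromoetherification of diol 4 ⇒ allyl opening of Sharpless epoxide 2 from geraniol, which fixes the adjacent CH and C–O stereocentres.
5. Ring order: oxane (step 3), then carbocycle (step 6); the carbocycle halogens come last (steps 7–9).

Key step: step 6

Remark: the facial sense of the Shi epoxidation in step 7 is assigned by analogy with 1-substituted cyclohexenes (the D-fructose-derived ketone gives (R,R)-1-phenylcyclohexene oxide).

Step 1
Reactants: 1 geraniol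
Product: 2 [(2S,3S)-3-methyl-3-(4-methylpent-3-en-1-yl)oxiran-2-yl]methanol
Conditions: Ti(OiPr)4 (5 mol%), L-(+)-diethyl tartrate (6 mol%), t-BuOOH, 4 Å MS, CH2Cl2, −20 °C
Reagents that add atoms: tert-butyl hydroperoxide, CC(C)(C)OO
Why: Sharpless asymmetric epoxidation: the titanium tartrate complex binds the allylic hydroxyl and delivers oxygen only to the 2,3-alkene, L-(+)-tartrate setting both epoxide carbons as (2S,3S), while the remote trisubstituted alkene has no directing OH and should stay untouched.

Step 2
Reactants: 2 [(2S,3S)-3-methyl-3-(4-methylpent-3-en-1-yl)oxiran-2-yl]methanol; 3 allylmagnesium chloride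
Product: 4 (2R,3S)-3,7-dimethyl-2-(prop-2-en-1-yl)oct-6-ene-1,3-diol
Conditions: 3 (3 equiv), CuBr·SMe2 (10 mol%), THF, −40 → 0 °C; aq. NH4Cl
Reagents that add atoms: none
Why: Copper-catalysed SN2 opening of a 2,3-epoxy alcohol by a Grignard reagent: attack should occur with inversion at the CH epoxide carbon, the only one open to backside approach because its neighbour is fully substituted, so the new CH stereocentre is set relative to the retained tertiary carbinol and both adjacent stereocentres derive from one Sharpless epoxide.

Step 3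
Reactants: 4 (2R,3S)-3,7-dimethyl-2-(prop-2-en-1-yl)oct-6-ene-1,3-diol
Product: 5 (2R)-2-[(2S,5R)-5-bromo-2,6,6-trimethyloxan-2-yl]pent-4-en-1-ol
Conditions: NBS (1.05 equiv), (CF3)2CHOH, 4 Å MS, 0 °C
Reagents that add atoms: N-bromosuccinimide, O=C1CCC(=O)N1Br
Why: Bromonium-induced 6-endo (Markovnikov) bromoetherification of a tertiary alcohol onto a trisubstituted alkene: oxygen adds anti to bromine at the dimethyl-substituted carbon through a chair transition state with bromine and the branched chain equatorial, which should set the CHBr centre R (bromine trans to the branched chain), and one equivalent of NBS is consumed by the far more nucleophilic trisubstituted alkene before the allyl group.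

Step 4
Reactants: 5 (2R)-2-[(2S,5R)-5-bromo-2,6,6-trimethyloxan-2-yl]pent-4-en-1-ol
Product: 6 (2R)-2-[(2S,5R)-5-bromo-2,6,6-trimethyloxan-2-yl]pent-4-en-1-yl trifluoromethanesulfonate
Conditions: Tf2O, 2,6-lutidine, CH2Cl2, −78 °C; cold work-up, used at once
Reagents that add atoms: trifluoromethanesulfonic anhydride, O=S(=O)(OS(=O)(=O)C(F)(F)F)C(F)(F)F
Why: Sulfonylation of the primary alcohol (triflate formation) creates a leaving group without touching a stereocentre, and the ether, the alkene and the hindered secondary bromide are inert to Tf2O at this temperature.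

Step 5
Reactants: 6 (2R)-2-[(2S,5R)-5-bromo-2,6,6-trimethyloxan-2-yl]pent-4-en-1-yl trifluoromethanesulfonate; 7 2-methylallylmagnesium chloride
Product: 8 (3R,6S)-3-bromo-2,2,6-trimethyl-6-[(4S)-7-methylocta-1,7-dien-4-yl]oxane
Conditions: 7 (2 equiv), CuBr·SMe2 (10 mol%), THF/Et2O, −78 → −20 °C
Reagents that add atoms: none
Why: Copper-catalysed sp3–sp3 coupling of a Grignard reagent with a primary alkyl triflate (SN2 at CH2): the symmetric 2-methylallyl nucleophile gives one product whichever terminus bonds, and the secondary bromide next to a quaternary carbon should not compete at low temperature.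

Step 6
Reactants: 8 (3R,6S)-3-bromo-2,2,6-trimethyl-6-[(4S)-7-methylocta-1,7-dien-4-yl]oxane
Product: 9 (3R,6S)-3-bromo-2,2,6-trimethyl-6-[(1S)-4-methylcyclohex-3-en-1-yl]oxane
Conditions: second-generation Grubbs catalyst RuCl2(=CHPh)(PCy3)(H2IMes) (5 mol%), CH2Cl2 (0.01 M), 40 °C
Reagents that add atoms: none
Why: Ring-closing olefin metathesis: the ruthenium methylidene first engages the unhindered allyl terminus, the resulting alkylidene adds across the 1,1-disubstituted alkene of the other arm to a ruthenacyclobutane, and cycloreversion joins the two internal alkene carbons as the ring C=C while ethene leaves and drives the reaction. The closest precedent is the routine closure of 2-methylocta-1,7-dienes to 1-methylcyclohexenes with this catalyst. The six-membered carbocycle is closed by [2+2] cycloaddition and cycloreversion at the metal, not by a polar or radical exo/endo attack. No stereocentre is created and the three existing ones are not touched. The selectivity needed is chemoselectivity and ring size, and the substrate secures both: only two alkenes remain (the prenyl alkene was consumed in step 3), they can pair only to a cyclohexene, the hindered secondary bromide and the ether are inert to the catalyst, and dilution suppresses dimerisation. The new double bond sits exactly between the two carbons that must carry Br and Cl, so both halogens can then be delivered anti across it.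

Step 7
Reactants: 9 (3R,6S)-3-bromo-2,2,6-trimethyl-6-[(1S)-4-methylcyclohex-3-en-1-yl]oxane
Product: 10 (3R,6S)-3-bromo-2,2,6-trimethyl-6-[(1R,3S,6S)-6-methyl-7-oxabicyclo[4.1.0]heptan-3-yl]oxane
Conditions: D-fructose-derived Shi ketone (30 mol%), Oxone (2KHSO5·KHSO4·K2SO4), K2CO3, Bu4NHSO4, MeCN/dimethoxymethane/aq. buffer pH 10.5, 0 °C
Reagents that add atoms: potassium peroxymonosulfate (the oxidant in Oxone), [K+].[O-]S(=O)(=O)OO
Why: Shi asymmetric epoxidation (chiral dioxirane, spiro transition state): the trisubstituted ring alkene is the only oxidisable site, the remote homoallylic stereocentre exerts little bias, and the D-fructose-derived ketone should deliver oxygen to the face trans to the oxanyl group, setting both epoxide carbons.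

Step 8
Reactants: 10 (3R,6S)-3-bromo-2,2,6-trimethyl-6-[(1R,3S,6S)-6-methyl-7-oxabicyclo[4.1.0]heptan-3-yl]oxane
Product: 11 (1R,2R,5S)-2-bromo-5-[(2S,5R)-5-bromo-2,6,6-trimethyloxan-2-yl]-2-methylcyclohexan-1-ol
Conditions: HBr (48% aq., 1.5 equiv), Et2O, −20 → 0 °C
Reagents that add atoms: hydrogen bromide, Br
Why: Acid-mediated epoxide opening by bromide: attack at the tertiary carbon with inversion is both the Markovnikov and the trans-diaxial (Fürst–Plattner) mode for this epoxide diastereomer, so a tertiary axial bromide cis to the oxanyl group and a secondary axial alcohol should result.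

Step 9
Reactants: 11 (1R,2R,5S)-2-bromo-5-[(2S,5R)-5-bromo-2,6,6-trimethyloxan-2-yl]-2-methylcyclohexan-1-ol
Product: 13 caespitane (3R,6S)-3-bromo-6-[(1S,3S,4S)-3-bromo-4-chloro-4-methylcyclohexyl]-2,2,6-trimethyloxane, via chlorosulfite ester 12 (not isolated)
Conditions: SOCl2, pyridine, CH2Cl2, −20 → 23 °C
Reagents that add atoms: thionyl chloride, O=S(Cl)Cl
Why: Deoxychlorination with neighbouring-group participation: the axial bromine anti-periplanar to the chlorosulfite displaces it to a bromonium ion on the ring face cis to the oxanyl group, and chloride should open this ion anti at the tertiary carbon (Markovnikov), which moves bromine to the CH carbon on the same face and places chlorine trans to it on the methyl-bearing carbon; any diaxial isomer from chloride capture at the secondary carbon shares the same ion pair and should funnel to 13 on warming through the known diaxial-to-diequatorial 1,2-halogen interchange.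

**Compound list**
1 | geraniol, (2E)-3,7-dimethylocta-2,6-dien-1-ol | CC(C)=CCC/C(C)=C/CO | starting material
2 | [(2S,3S)-3-methyl-3-(4-methylpent-3-en-1-yl)oxiran-2-yl]methanol | OC[C@@H]1O[C@@]1(C)CCC=C(C)C | intermediate
3 | allylmagnesium chloride | C=CC[Mg]Cl | starting material
4 | (2R,3S)-3,7-dimethyl-2-(prop-2-en-1-yl)oct-6-ene-1,3-diol | C=CC[C@H](CO)[C@@](C)(O)CCC=C(C)C | intermediate
5 | (2R)-2-[(2S,5R)-5-bromo-2,6,6-trimethyloxan-2-yl]pent-4-en-1-ol | CC1(C)O[C@](C)([C@@H](CO)CC=C)CC[C@H]1Br | intermediate
6 | (2R)-2-[(2S,5R)-5-bromo-2,6,6-trimethyloxan-2-yl]pent-4-en-1-yl trifluoromethanesulfonate | CC1(C)O[C@](C)([C@@H](COS(=O)(=O)C(F)(F)F)CC=C)CC[C@H]1Br | intermediate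
7 | 2-methylallylmagnesium chloride | CC(=C)C[Mg]Cl | starting material
8 | (3R,6S)-3-bromo-2,2,6-trimethyl-6-[(4S)-7-methylocta-1,7-dien-4-yl]oxane | CC1(C)O[C@](C)([C@@H](CCC(C)=C)CC=C)CC[C@H]1Br | intermediate
9 | (3R,6S)-3-bromo-2,2,6-trimethyl-6-[(1S)-4-methylcyclohex-3-en-1-yl]oxane | CC1(C)O[C@](C)([C@H]2CCC(C)=CC2)CC[C@H]1Br | intermediate
10 | (3R,6S)-3-bromo-2,2,6-trimethyl-6-[(1R,3S,6S)-6-methyl-7-oxabicyclo[4.1.0]heptan-3-yl]oxane | CC1(C)O[C@](C)([C@H]2CC[C@]3(C)O[C@@H]3C2)CC[C@H]1Br | intermediate
11 | (1R,2R,5S)-2-bromo-5-[(2S,5R)-5-bromo-2,6,6-trimethyloxan-2-yl]-2-methylcyclohexan-1-ol | CC1(C)O[C@](C)([C@H]2CC[C@@](C)(Br)[C@H](O)C2)CC[C@H]1Br | intermediate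
12 | chlorosulfite ester of 11 | CC1(C)O[C@](C)([C@H]2CC[C@@](C)(Br)[C@H](OS(=O)Cl)C2)CC[C@H]1Br | intermediate (not isolated)
13 | caespitane, (3R,6S)-3-bromo-6-[(1S,3S,4S)-3-bromo-4-chloro-4-methylcyclohexyl]-2,2,6-trimethyloxane | CC1(C)O[C@](C)([C@H]2CC[C@](C)(Cl)[C@@H](Br)C2)CC[C@H]1Br | target

**Step count**
Total steps: 9. Longest linear sequence: 9 steps (geraniol 1 to caespitane 13).

**Steps most likely to fail, with fallbacks**

Step 3. The tertiary hydroxyl may attack the secondary bromonium carbon (5-exo closure to the oxolane regioisomer) instead of the dimethyl-substituted carbon. The fallback sets out from 4 and comes back at 5, and makes the ether bond under thermodynamic control. Shi epoxidation of the trisubstituted alkene of 4 with the enantiomeric (L-fructose-derived) ketone should give the (S)-configured epoxy diol (2R,3S)-5-[(2S)-3,3-dimethyloxiran-2-yl]-3-methyl-2-(prop-2-en-1-yl)pentane-1,3-diol F1. Li2NiBr4 in THF should open it at the CH carbon with inversion to the bromo triol (2R,3S,6R)-6-bromo-3,7-dimethyl-2-(prop-2-en-1-yl)octane-1,3,7-triol F2. Catalytic camphorsulfonic acid in CH2Cl2 then ionises the C(CH3)2–OH with assistance from the neighbouring bromine, and the other tertiary hydroxyl closes the six-membered ether to give 5.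

Step 9. Chloride may be captured at the secondary bromonium carbon (substitution without bromine shift), or HBr may be lost from the tertiary bromide. The fallback sets out from 10 and comes back at 13. Epoxide 10 would be isomerised with diethylaluminium 2,2,6,6-tetramethylpiperidide to the exocyclic allylic alcohol (1R,5S)-5-[(2S,5R)-5-bromo-2,6,6-trimethyloxan-2-yl]-2-methylidenecyclohexan-1-ol F3. Appel bromination (CBr4, PPh3, CH2Cl2, 0 °C) with inversion should give the equatorial allylic bromide (3R,6S)-3-bromo-6-[(1S,3S)-3-bromo-4-methylidenecyclohexyl]-2,2,6-trimethyloxane F4, whose carbinol carbon is no longer next to a quaternary centre. Anhydrous HCl at −40 °C then adds in the Markovnikov sense through the same bromine-bridged tertiary cation, chloride entering anti to bromine, to give 13.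

Step 7. Facial selectivity may be low, because the catalyst has to control it without help from the remote stereocentre. The fallback sets out from 9 and comes back at 10, and replaces reagent control by a chemical kinetic separation. Unselective epoxidation of 9 with mCPBA should give 10 together with its diastereomer (3R,6S)-3-bromo-2,2,6-trimethyl-6-[(1S,3S,6R)-6-methyl-7-oxabicyclo[4.1.0]heptan-3-yl]oxane F5. Pyrrolidine in water at reflux should open only F5, by trans-diaxial attack at its CH carbon, to the amino alcohol (1R,2R,4S)-4-[(2S,5R)-5-bromo-2,6,6-trimethyloxan-2-yl]-1-methyl-2-(pyrrolidin-1-yl)cyclohexan-1-ol F6, which is removed by acid extraction. Epoxide 10 is left, because its only diaxial opening would need attack at the tertiary carbon.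

**Further compounds**
F1 | step 3 | (2R,3S)-5-[(2S)-3,3-dimethyloxiran-2-yl]-3-methyl-2-(prop-2-en-1-yl)pentane-1,3-diol | C=CC[C@H](CO)[C@@](C)(O)CC[C@@H]1OC1(C)C
F2 | step 3 | (2R,3S,6R)-6-bromo-3,7-dimethyl-2-(prop-2-en-1-yl)octane-1,3,7-triol | C=CC[C@H](CO)[C@@](C)(O)CC[C@@H](Br)C(C)(C)O
F3 | step 9 | (1R,5S)-5-[(2S,5R)-5-bromo-2,6,6-trimethyloxan-2-yl]-2-methylidenecyclohexan-1-ol | CC1(C)O[C@](C)([C@H]2CCC(=C)[C@H](O)C2)CC[C@H]1Br
F4 | step 9 | (3R,6S)-3-bromo-6-[(1S,3S)-3-bromo-4-methylidenecyclohexyl]-2,2,6-trimethyloxane | CC1(C)O[C@](C)([C@H]2CCC(=C)[C@@H](Br)C2)CC[C@H]1Br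
F5 | step 7 | (3R,6S)-3-bromo-2,2,6-trimethyl-6-[(1S,3S,6R)-6-methyl-7-oxabicyclo[4.1.0]heptan-3-yl]oxane | CC1(C)O[C@](C)([C@H]2CC[C@@]3(C)O[C@H]3C2)CC[C@H]1Br
F6 | step 7 | (1R,2R,4S)-4-[(2S,5R)-5-bromo-2,6,6-trimethyloxan-2-yl]-1-methyl-2-(pyrrolidin-1-yl)cyclohexan-1-ol | CC1(C)O[C@](C)([C@H]2CC[C@@](C)(O)[C@H](N3CCCC3)C2)CC[C@H]1Br
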